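The ratio of amber's slope to ochre's reads 35.0: amber holds 3.5% of L at 5.00 min and 8 °C, ochre 0.5% at 25.0 min and −25 °C. Amber differs from ochre in more than temperature: its charged c_G is 2.98 times ochre's and its charged c_X 2.00 times, so I do not divide that ratio among the settings.

Teal is ochre's neighbour at the same temperature, with c_G charged at 1.80 mM against ochre's 1.32 mM. Yet teal ends at 0.3%, and that difference from ochre is within reach of a scatter of 0.3 percentage points. Both end low because their pace lies far under amber's.

| flask | X | E | G | temperature | remark | time |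
|---|---|---|---|---|---|---|
| teal | 0.050 M | 0.50 equiv | 3.6 mol% | −25 °C | run made earlier |  |
| amber | 0.050 M | 0.50 equiv | 7.9 mol% | 8 °C | run made earlier |  |
| ochre | 0.025 M | 0.50 equiv | 5.3 mol% | −25 °C | run made earlier |  |
| eta | 0.050 M | 0.500 equiv | 5.3 mol% | −10 °C |  | 10 min |
| epsilon | 0.050 M | 0.500 equiv | 5.3 mol% | 20 °C |  | 10 min |
| gamma | 0.050 M | 0.500 equiv | 5.3 mol% |  | at −40 °C until 3.0 min, from then on at 20 °C | 10 min |
| alpha | 0.050 M | 0.500 equiv | 5.3 mol% | −40 °C |  | 10 min |

| run | time / min | L / % |
|---|---|---|
| teal | 6.00 | 0 |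
| teal | 12.0 | 0 |
| teal | 20.0 | 0 |
| teal | 25.0 | 0.3 |
| amber | 0.417 | 0.5 |
| amber | 0.833 | 0.4 |
| amber | 2.00 | 1.8 |
| amber | 5.00 | 3.5 |
| ochre | 3.00 | 0.1 |
| ochre | 8.00 | 0 |
| ochre | 15.0 | 0.3 |
| ochre | 25.0 | 0.5 |

(each reading ± 0.3 percentage points)

- the flask that comes out highest in amount of L, in percent of the X and E together charged, or "all alike" when all lie within 1.5 percentage points (eta / epsilon / gamma / alpha / all alike)
- L at the end, in percent of the X and E together charged, eta
- L at the end, in percent of the X and E together charged, epsilon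
- L at the end, in percent of the X and E together charged, gamma
- L at the end, in percent of the X and E together charged, alpha

- in a conversion E counts as not yet reacted

So I read the cold start of gamma as a lag time. Ochre's pace, carried over the hold, gives

L in the hold = 0.0600%

and that is far less than amber's reading, though ochre stood warmer than gamma's hold. What counts for gamma is therefore

t_w = t − t_hold = 7.00 min

This warm time is the stretch a flask spends at its working temperature after a cold hold. I expect gamma to be epsilon read at that time. Epsilon has the longer warm time, so I put it above gamma, with gamma's share of it near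

t_w / t = 0.700

or somewhat above that, if epsilon's curve bends as X is used.

The forecast names epsilon, with 0.7% for eta, 13% for epsilon, 9.5% for gamma and 0.03% for alpha, “assuming the cold hold does nothing”. Its gamma is 0.731 of its epsilon.

    X ⇌ E (K = 0.655, k = 1.21 /min, Ea = 83.0 kJ/mol, ΔH = −53.0 kJ/mol)
    X + G → G + L (k = 56.8 /M/min, Ea = 61.0 kJ/mol)
    G + E → G + D (k = 69.1 /M/min, Ea = 59.0 kJ/mol)
    2 G ⇌ Z, settled at all times (K = 960 /M, ΔH = −72.0 kJ/mol)
    X → J (k = 0.0500 /min, Ea = 80.0 kJ/mol)
    (constants at 20 °C)

Epsilon comes out highest at 21.5%, with gamma at 16.9%, eta at 0.405% and alpha at 0%. Gamma is 0.786 of epsilon, above 0.700. At the change, 3.00 min, gamma holds 0% of L. Gamma reaches half conversion at 10.8 min and epsilon at 7.85 min, a gap of 2.95 min, so gamma's warm time to that mark is 7.85 min. The neighbour of gamma read at 4.0 min has a warm time of 1.00 min and holds 3.18% of L.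

The earlier runs and the new flask come from a simulation for an exercise; noise was put on by code.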